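**Strategy.** The cycloheptane ring C2–C3–C4–C5–C6–C7–C8 (tricyclo[5.4.0.0(2,8)]undecane numbering; C3 bears the isobutyrate, C5 the methacrylate, C11 is the ketone) is opened at C3–C4, inside its 1,3-dioxygenated C3–C4–C5 unit. The key step closes it last by an intramolecular aldol condensation: a methyl ketone on the gem-dimethyl carbon C6 attacks a non-enolisable aldehyde on the quaternary C2, the two chains being held 1,3-cis on one face of the cyclobutane of a bicyclo[3.1.1]heptenone made by a crossed vinylketene–alkene (2+2) cycloaddition. Catalyst-controlled borylation then sets C3, and an Evans–Tishchenko reduction installs the isobutyrate and the anti C5 carbinol together.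

Key step: step 12

Assumption: the cycloadduct of step 7 is carried on as its exocyclic-methylene isomer (an endocyclic isomer would converge at 22), and in the two catalyst-controlled steps (4 and 13) the catalyst antipode is the one that gives the configuration drawn.

Locants C1–C11 in the Why lines are those of the target tricycle.

Step 1
Reactants: 1 1-[(tert-butyldimethylsilyl)oxy]propan-2-one; 2 diethyl {2-[methoxy(methyl)amino]-2-oxoethyl}phosphonate
Product: 3 (2E)-4-[(tert-butyldimethylsilyl)oxy]-N-methoxy-N,3-dimethylbut-2-enamide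
Conditions: NaH, THF, 0 °C → rt
Reagents that add atoms: none
Why: Horner–Wadsworth–Emmons olefination of the methyl ketone with the stabilised phosphonate anion is expected to favour the E amide (carbonyl trans to the larger CH2OSi group), the minor Z isomer being removed by chromatography.

Step 2
Reactants: 3 (2E)-4-[(tert-butyldimethylsilyl)oxy]-N-methoxy-N,3-dimethylbut-2-enamide
Product: 4 (2E)-4-[(tert-butyldimethylsilyl)oxy]-3-methylbut-2-enal
Conditions: i-Bu2AlH, THF, −78 °C; aq. Rochelle salt
Reagents that add atoms: none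
Why: Hydride reduction of a Weinreb amide stops at the chelated tetrahedral aluminate, which releases the enal only on work-up, so neither over-reduction nor loss of alkene geometry is expected.

Step 3
Reactants: 5 methyl 3-methylbut-2-enoate
Product: 6 tert-butyl[(1-methoxy-3-methylbuta-1,3-dien-1-yl)oxy]dimethylsilane
Conditions: LiN(i-Pr)2, THF, −78 °C; then TBSCl, DMPU
Reagents that add atoms: tert-butyldimethylsilyl chloride, CC(C)(C)[Si](C)(C)Cl
Why: Kinetic γ-deprotonation of the unsaturated ester and O-silylation of the dienolate is the standard preparation of a silyl dienol ether (silyl ketene acetal formation), and no stereocentre is formed.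

Step 4
Reactants: 4 (2E)-4-[(tert-butyldimethylsilyl)oxy]-3-methylbut-2-enal; 6 tert-butyl[(1-methoxy-3-methylbuta-1,3-dien-1-yl)oxy]dimethylsilane
Product: 8 methyl (2E,5S,6E)-8-[(tert-butyldimethylsilyl)oxy]-5-hydroxy-3,7-dimethylocta-2,6-dienoate, via trichlorosilyl ether 7 (not isolated)
Conditions: SiCl4, chiral binaphthyldiamine-derived bisphosphoramide (5 mol %), i-Pr2NEt (cat.), CH2Cl2, −78 °C; aq. KF/NaHCO3
Reagents that add atoms: none
Why: A catalytic enantioselective vinylogous Mukaiyama aldol addition (Lewis-base-activated SiCl4) should join the γ-carbon of the dienolate to the conjugated aldehyde, the chiral bisphosphoramide setting the 5S carbinol (the future C11) by catalyst control.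

Step 5
Reactants: 8 methyl (2E,5S,6E)-8-[(tert-butyldimethylsilyl)oxy]-5-hydroxy-3,7-dimethylocta-2,6-dienoate
Product: 9 methyl (2E,5S,6E)-5,8-bis[(tert-butyldimethylsilyl)oxy]-3,7-dimethylocta-2,6-dienoate
Conditions: TBSOTf, 2,6-lutidine, CH2Cl2, 0 °C
Reagents that add atoms: tert-butyldimethylsilyl trifluoromethanesulfonate, CC(C)(C)[Si](C)(C)OS(=O)(=O)C(F)(F)F
Why: Silylation of the secondary allylic alcohol with a silyl triflate and a hindered base is routine protection and leaves the stereocentre untouched.

Step 6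
Reactants: 9 methyl (2E,5S,6E)-5,8-bis[(tert-butyldimethylsilyl)oxy]-3,7-dimethylocta-2,6-dienoate
Product: 10 (2E,5S,6E)-5,8-bis[(tert-butyldimethylsilyl)oxy]-3,7-dimethylocta-2,6-dienoic acid
Conditions: LiOH, THF/MeOH/H2O, rt; 1 M HCl to pH 4, 0 °C
Reagents that add atoms: lithium hydroxide, [Li+].[OH-]
Why: Mild saponification of the methyl ester should leave both silyl ethers and both alkene geometries intact (ester hydrolysis).

Step 7
Reactants: 10 (2E,5S,6E)-5,8-bis[(tert-butyldimethylsilyl)oxy]-3,7-dimethylocta-2,6-dienoic acid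
Product: 13 4-[(tert-butyldimethylsilyl)oxy]-7-{[(tert-butyldimethylsilyl)oxy]methyl}-7-methyl-2-methylidenebicyclo[3.1.1]heptan-6-one, via acid chloride 11 (not isolated), via vinylketene 12 (not isolated)
Conditions: Me2C=C(Cl)NMe2, CH2Cl2, 0 °C → rt; solvent exchange; slow addition to Et3N, PhMe, reflux (high dilution)
Reagents that add atoms: none
Why: Dehydrochlorination at the γ-methyl group gives a vinylketene whose carbonyl carbon bonds to the less substituted alkene carbon and whose α-carbon bonds to the fully substituted one in a crossed intramolecular ketene–alkene (2+2) cycloaddition, the established entry from geranic-type acid chlorides to bicyclo[3.1.1]heptan-6-ones; suprafacial addition to the E alkene places the methyl syn and the CH2OSi group anti to the new three-carbon bridge, and the silyloxy stereocentre, which avoids that syn methyl by lying on the side of the carbonyl bridge, should select the face of addition and so fix C1, C2 and C8, any minor diastereomer being separated.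

Step 8
Reactants: 13 bicyclic cyclobutanone; 14 diethyl (3-oxobutan-2-yl)phosphonate
Product: 15 3-{4-[(tert-butyldimethylsilyl)oxy]-7-{[(tert-butyldimethylsilyl)oxy]methyl}-7-methyl-2-methylidenebicyclo[3.1.1]heptan-6-ylidene}butan-2-one
Conditions: NaH, DME, reflux
Reagents that add atoms: none
Why: The cyclobutanone is non-enolisable (both α-carbons are bridgeheads) and strain-activated, so a Horner–Wadsworth–Emmons olefination with the α-branched ketophosphonate should be feasible under forcing conditions, and the geometry of the tetrasubstituted alkene is of no consequence.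

Step 9
Reactants: 15 tetrasubstituted enone
Product: 17 3-{4-[(tert-butyldimethylsilyl)oxy]-7-{[(tert-butyldimethylsilyl)oxy]methyl}-7-methyl-2-methylidenebicyclo[3.1.1]heptan-6-yl}-3-methylbutan-2-one, via lithium enolate 16 (not isolated)
Conditions: Li, NH3(l)/THF, t-BuOH (1 equiv), −78 °C; then MeI, −78 → −33 °C
Reagents that add atoms: iodomethane, CI
Why: Dissolving-metal reduction of the enone gives the regiodefined lithium enolate, which is C-methylated to the quaternary C6 (reductive alkylation of an enone), while the β-proton is delivered to C7 from the face of the three-carbon bridge because the opposite face lies under the cyclobutane and is blocked by the 1,3-cis CH2OSi group on C2, so the side chain ends up cis to that group.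

Step 10
Reactants: 17 bis-silyl methyl ketone
Product: 18 3-[4-hydroxy-7-(hydroxymethyl)-7-methyl-2-methylidenebicyclo[3.1.1]heptan-6-yl]-3-methylbutan-2-one
Conditions: HF·pyridine, THF, 0 °C → rt
Reagents that add atoms: none
Why: Fluoride-mediated cleavage of both silyl ethers (desilylation) is orthogonal to the ketone and the isolated alkene.

Step 11
Reactants: 18 keto diol
Product: 19 7-methyl-2-methylidene-6-(2-methyl-3-oxobutan-2-yl)-4-oxobicyclo[3.1.1]heptane-7-carbaldehyde
Conditions: Dess–Martin periodinane, CH2Cl2, 0 °C → rt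
Reagents that add atoms: none
Why: Dess–Martin oxidation converts the primary alcohol into the aldehyde and the secondary alcohol into the ketone under neutral conditions, and no epimerisable centre is present (the ketone α-carbon is a bridgehead and the aldehyde sits on a quaternary carbon).

Step 12
Reactants: 19 keto aldehyde
Product: 22 2,6,6,9-tetramethyltricyclo[5.4.0.0(2,8)]undeca-3,9-diene-5,11-dione, via conjugated keto aldehyde 20 (not isolated), via aldol adduct 21 (not isolated)
Conditions: NaOMe (0.3 equiv), MeOH, 0 → 40 °C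
Reagents that add atoms: none
Why: Methoxide first moves the exocyclic alkene into conjugation with the C11 ketone (through the dienolate) to give 20, then reversibly enolises the methyl ketone, whose carbon C4 adds to the non-enolisable aldehyde carbon C3 to give aldol 21, and E1cB loss of water gives the conjugated cycloheptenone 22. The closest known reaction type is the intramolecular crossed (Claisen–Schmidt) aldol condensation of a methyl ketone with a non-enolisable aldehyde. The ring closes in a 7-(enolendo)-exo-trig mode, helped by the fact that the formyl group on C2 and the acyl-bearing C6 on C7 are 1,3-cis on the same face of the cyclobutane, a two-atom bridge apart. No lasting stereocentre is created, since the C3 carbinol of 21 is erased on dehydration and the ring alkene can only be cis. The step needs the enolate to choose the aldehyde over the C11 ketone and over γ-enolate pathways; the aldehyde is the more electrophilic carbonyl, the C11 ketone lies on the opposite face of the cyclobutane, every competing addition is reversible, and only the dehydration to 22 is a thermodynamic sink.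

Step 13
Reactants: 22 tricyclic dienedione
Product: 24 3-hydroxy-2,6,6,9-tetramethyltricyclo[5.4.0.0(2,8)]undec-9-ene-5,11-dione (hydroxyl cis to C1), via pinacol boronate 23 (not isolated)
Conditions: B2pin2, CuCl (5 mol %), NaOt-Bu (10 mol %), 2,3-bis(tert-butylmethylphosphino)quinoxaline (single enantiomer, 6 mol %), MeOH (2 equiv), THF, rt; then NaBO3·4H2O, THF/H2O
Reagents that add atoms: sodium perborate, O[B-]1(O)OO[B-](O)(O)OO1.[Na+].[Na+] (source of the C3 oxygen); bis(pinacolato)diboron, CC1(C)OB(OC1(C)C)B1OC(C)(C)C(C)(C)O1 (boron retained only in 23)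
Why: Copper-catalysed asymmetric conjugate borylation should occur at the β-monosubstituted cycloheptenone and not at the β,β-disubstituted ring enone, the chiral bisphosphine setting C3 by catalyst control because the two faces of C3 differ in the substrate only through remote groups, and perborate oxidation replaces boron by oxygen with retention.

Step 14
Reactants: 24 β-hydroxy ketone
Product: 26 5-hydroxy-2,6,6,9-tetramethyl-11-oxotricyclo[5.4.0.0(2,8)]undec-9-en-3-yl 2-methylpropanoate (3,5-anti), via hemiacetal 25 (not isolated)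
Conditions: i-PrCHO (8 equiv), SmI2 (0.3 equiv), THF, −10 °C
Reagents that add atoms: isobutyraldehyde, CC(C)C=O
Why: In the Evans–Tishchenko reduction the C3 hydroxyl forms a samarium-bound hemiacetal with isobutyraldehyde and delivers its hydride intramolecularly to the C5 ketone on the face cis to the C3 oxygen, which gives the 3,5-anti carbinol and leaves the isobutyryl group on the C3 oxygen.

Step 15
Reactants: 26 hydroxy isobutyrate
Product: 27 2,6,6,9-tetramethyl-3-(2-methylpropanoyloxy)-11-oxotricyclo[5.4.0.0(2,8)]undec-9-en-5-yl 2-methylprop-2-enoate (CNP0214356.1)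
Conditions: methacrylic anhydride, Et3N, DMAP (cat.), CH2Cl2, 0 °C → rt
Reagents that add atoms: methacrylic anhydride, CC(=C)C(=O)OC(=O)C(C)=C
Why: DMAP-catalysed acylation of the remaining secondary alcohol should proceed without acyl migration because the two oxygens are trans on the seven-membered ring (esterification).

**Compound list**

1 | 1-[(tert-butyldimethylsilyl)oxy]propan-2-one | CC(=O)CO[Si](C)(C)C(C)(C)C | starting material
2 | diethyl {2-[methoxy(methyl)amino]-2-oxoethyl}phosphonate | CCOP(=O)(CC(=O)N(C)OC)OCC | starting material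
3 | (2E)-4-[(tert-butyldimethylsilyl)oxy]-N-methoxy-N,3-dimethylbut-2-enamide | CON(C)C(=O)/C=C(\C)/CO[Si](C)(C)C(C)(C)C | intermediate
4 | (2E)-4-[(tert-butyldimethylsilyl)oxy]-3-methylbut-2-enal | O=C/C=C(\C)/CO[Si](C)(C)C(C)(C)C | intermediate
5 | methyl 3-methylbut-2-enoate | COC(=O)C=C(C)C | starting material
6 | tert-butyl[(1-methoxy-3-methylbuta-1,3-dien-1-yl)oxy]dimethylsilane (ketene acetal geometry not defined) | COC(O[Si](C)(C)C(C)(C)C)=CC(C)=C | intermediate
7 | methyl (2E,5S,6E)-8-[(tert-butyldimethylsilyl)oxy]-3,7-dimethyl-5-[(trichlorosilyl)oxy]octa-2,6-dienoate (formed in situ) | COC(=O)/C=C(\C)/C[C@H](O[Si](Cl)(Cl)Cl)/C=C(\C)/CO[Si](C)(C)C(C)(C)C | intermediate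
8 | methyl (2E,5S,6E)-8-[(tert-butyldimethylsilyl)oxy]-5-hydroxy-3,7-dimethylocta-2,6-dienoate | COC(=O)/C=C(\C)/C[C@H](O)/C=C(\C)/CO[Si](C)(C)C(C)(C)C | intermediate
9 | methyl (2E,5S,6E)-5,8-bis[(tert-butyldimethylsilyl)oxy]-3,7-dimethylocta-2,6-dienoate | COC(=O)/C=C(\C)/C[C@H](O[Si](C)(C)C(C)(C)C)/C=C(\C)/CO[Si](C)(C)C(C)(C)C | intermediate
10 | (2E,5S,6E)-5,8-bis[(tert-butyldimethylsilyl)oxy]-3,7-dimethylocta-2,6-dienoic acid | OC(=O)/C=C(\C)/C[C@H](O[Si](C)(C)C(C)(C)C)/C=C(\C)/CO[Si](C)(C)C(C)(C)C | intermediate
11 | (2E,5S,6E)-5,8-bis[(tert-butyldimethylsilyl)oxy]-3,7-dimethylocta-2,6-dienoyl chloride (formed in situ) | ClC(=O)/C=C(\C)/C[C@H](O[Si](C)(C)C(C)(C)C)/C=C(\C)/CO[Si](C)(C)C(C)(C)C | intermediate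
12 | (5S,6E)-5,8-bis[(tert-butyldimethylsilyl)oxy]-7-methyl-3-methylideneocta-1,6-dien-1-one, the vinylketene (formed in situ) | O=C=CC(=C)C[C@H](O[Si](C)(C)C(C)(C)C)/C=C(\C)/CO[Si](C)(C)C(C)(C)C | intermediate
13 | 4-[(tert-butyldimethylsilyl)oxy]-7-{[(tert-butyldimethylsilyl)oxy]methyl}-7-methyl-2-methylidenebicyclo[3.1.1]heptan-6-one (7-methyl syn to the C2–C4 bridge, silyloxymethyl anti, 4-silyloxy on the side of the carbonyl bridge) | CC(C)(C)[Si](C)(C)OC[C@@]2(C)[C@@H]3[C@@H](O[Si](C)(C)C(C)(C)C)CC(=C)[C@H]2C3=O | intermediate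
14 | diethyl (3-oxobutan-2-yl)phosphonate | CCOP(=O)(OCC)C(C)C(C)=O | starting material
15 | 3-{4-[(tert-butyldimethylsilyl)oxy]-7-{[(tert-butyldimethylsilyl)oxy]methyl}-7-methyl-2-methylidenebicyclo[3.1.1]heptan-6-ylidene}butan-2-one (alkene geometry not defined) | CC(C)(C)[Si](C)(C)OC[C@@]2(C)[C@@H]3[C@@H](O[Si](C)(C)C(C)(C)C)CC(=C)[C@H]2C3=C(C)C(C)=O | intermediate
16 | lithium enolate of 17, O-lithiated at the C5 oxygen with a C5=C6 double bond (formed in situ) | CC(C)(C)[Si](C)(C)OC[C@@]2(C)[C@@H]3[C@@H](O[Si](C)(C)C(C)(C)C)CC(=C)[C@H]2[C@@H]3C(C)=C(C)O[Li] | intermediate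
17 | 3-{4-[(tert-butyldimethylsilyl)oxy]-7-{[(tert-butyldimethylsilyl)oxy]methyl}-7-methyl-2-methylidenebicyclo[3.1.1]heptan-6-yl}-3-methylbutan-2-one (C6 side chain anti to the C2–C4 bridge, cis to the silyloxymethyl group) | CC(C)(C)[Si](C)(C)OC[C@@]2(C)[C@@H]3[C@@H](O[Si](C)(C)C(C)(C)C)CC(=C)[C@H]2[C@@H]3C(C)(C)C(C)=O | intermediate
18 | 3-[4-hydroxy-7-(hydroxymethyl)-7-methyl-2-methylidenebicyclo[3.1.1]heptan-6-yl]-3-methylbutan-2-one | OC[C@@]2(C)[C@@H]3[C@@H](O)CC(=C)[C@H]2[C@@H]3C(C)(C)C(C)=O | intermediate
19 | 7-methyl-2-methylidene-6-(2-methyl-3-oxobutan-2-yl)-4-oxobicyclo[3.1.1]heptane-7-carbaldehyde | O=C[C@@]2(C)[C@@H]3C(=O)CC(=C)[C@H]2[C@@H]3C(C)(C)C(C)=O | intermediate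
20 | 2,7-dimethyl-6-(2-methyl-3-oxobutan-2-yl)-4-oxobicyclo[3.1.1]hept-2-ene-7-carbaldehyde (formed in situ) | O=C[C@@]2(C)[C@@H]3C(=O)C=C(C)[C@H]2[C@@H]3C(C)(C)C(C)=O | intermediate
21 | 3-hydroxy-2,6,6,9-tetramethyltricyclo[5.4.0.0(2,8)]undec-9-ene-5,11-dione, both C3 epimers (formed in situ) | O=C1CC(O)[C@@]2(C)[C@@H]3C(=O)C=C(C)[C@H]2[C@@H]3C1(C)C | intermediate
22 | 2,6,6,9-tetramethyltricyclo[5.4.0.0(2,8)]undeca-3,9-diene-5,11-dione | O=C1C=C[C@@]2(C)[C@@H]3C(=O)C=C(C)[C@H]2[C@@H]3C1(C)C | intermediate
23 | 2,6,6,9-tetramethyl-3-(4,4,5,5-tetramethyl-1,3,2-dioxaborolan-2-yl)tricyclo[5.4.0.0(2,8)]undec-9-ene-5,11-dione (formed in situ) | O=C1C[C@@H](B4OC(C)(C)C(C)(C)O4)[C@@]2(C)[C@@H]3C(=O)C=C(C)[C@H]2[C@@H]3C1(C)C | intermediate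
24 | 3-hydroxy-2,6,6,9-tetramethyltricyclo[5.4.0.0(2,8)]undec-9-ene-5,11-dione (hydroxyl cis to C1) | O=C1C[C@@H](O)[C@@]2(C)[C@@H]3C(=O)C=C(C)[C@H]2[C@@H]3C1(C)C | intermediate
25 | hemiacetal of 24 with isobutyraldehyde at the C3 oxygen, samarium-bound in the flask, drawn in neutral form (formed in situ) | O=C1C[C@@H](OC(O)C(C)C)[C@@]2(C)[C@@H]3C(=O)C=C(C)[C@H]2[C@@H]3C1(C)C | intermediate
26 | 5-hydroxy-2,6,6,9-tetramethyl-11-oxotricyclo[5.4.0.0(2,8)]undec-9-en-3-yl 2-methylpropanoate (3,5-anti) | O[C@@H]1C[C@@H](OC(=O)C(C)C)[C@@]2(C)[C@@H]3C(=O)C=C(C)[C@H]2[C@@H]3C1(C)C | intermediate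
27 | 2,6,6,9-tetramethyl-3-(2-methylpropanoyloxy)-11-oxotricyclo[5.4.0.0(2,8)]undec-9-en-5-yl 2-methylprop-2-enoate (CNP0214356.1) | C=C(C)C(=O)O[C@@H]1C[C@@H](OC(=O)C(C)C)[C@@]2(C)[C@@H]3C(=O)C=C(C)[C@H]2[C@@H]3C1(C)C | target

**Step count and risk**

Total step count: 15. Longest linear sequence: 14 steps (steps 1, 2 and 4 to 15; step 3 prepares the dienol ether on a side branch).

Steps most likely to fail:

Step 13. The copper–boryl species may fail to add to the neopentyl β-carbon, or may add with poor facial selectivity, since the two faces of C3 differ only through remote groups. The fallback sets out from 22 and introduces the C3 oxygen without a chiral catalyst. Nucleophilic epoxidation (t-BuOOH, DBU, CH2Cl2) of the cycloheptenone should give the 3,4-epoxy ketone F1 as a mixture of both epoxide faces. SmI2 (THF/MeOH, −78 °C) then cleaves the C4–O bond to give 24 together with its C3 epimer F2, and the two are separated by chromatography. The unwanted epimer F2 is dehydrated (MsCl, Et3N, then DBU) back to 22 and recycled. The route is rejoined at 24.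

Step 8. The stabilised, α-branched phosphonate anion may not engage the hindered bridged ketone, or the adduct may not collapse to the tetrasubstituted alkene. The fallback sets out from 13 and replaces olefination by addition and oxidative transposition. But-2-en-2-yllithium (from 2-bromobut-2-ene and t-BuLi, Et2O, −78 °C) should add to the cyclobutanone from its open face to give the tertiary allylic alcohol F3. Oxidative 1,3-transposition with pyridinium chlorochromate (C5H5NH)[CrO3Cl] in CH2Cl2 (Babler–Dauben oxidation) then gives the enone, and the route is rejoined at 15.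

Step 9. Proton exchange between the lithium enolate and the methyl ketone product, or incomplete C-methylation of the hindered tetrasubstituted enolate, may give unmethylated or C4-methylated material. The fallback sets out from 13 and builds the quaternary C6 on a nitrile, which has a single acidic position. Peterson olefination with the lithium anion of 2-(trimethylsilyl)propanenitrile (THF, −78 °C → rt) should give the unsaturated nitrile F4. Mg in MeOH reduces the conjugated alkene, with the proton entering C7 from the open face, to give the saturated nitrile F5. LiN(i-Pr)2 and MeI then give the tertiary nitrile F6, and MeLi followed by aqueous acid converts the nitrile into the methyl ketone. The route is rejoined at 17.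

Further compounds
F1 | step 13 | 3,4-epoxy-2,6,6,9-tetramethyltricyclo[5.4.0.0(2,8)]undec-9-ene-5,11-dione (both epoxide faces) | O=C1C4OC4[C@@]2(C)[C@@H]3C(=O)C=C(C)[C@H]2[C@@H]3C1(C)C
F2 | step 13 | 3-hydroxy-2,6,6,9-tetramethyltricyclo[5.4.0.0(2,8)]undec-9-ene-5,11-dione, C3 epimer of 24 | O=C1C[C@H](O)[C@@]2(C)[C@@H]3C(=O)C=C(C)[C@H]2[C@@H]3C1(C)C
F3 | step 8 | 6-(but-2-en-2-yl)-4-[(tert-butyldimethylsilyl)oxy]-7-{[(tert-butyldimethylsilyl)oxy]methyl}-7-methyl-2-methylidenebicyclo[3.1.1]heptan-6-ol (carbinol configuration and alkene geometry not defined) | CC(C)(C)[Si](C)(C)OC[C@@]2(C)[C@@H]3[C@@H](O[Si](C)(C)C(C)(C)C)CC(=C)[C@H]2C3(O)C(C)=CC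
F4 | step 9 | 2-{4-[(tert-butyldimethylsilyl)oxy]-7-{[(tert-butyldimethylsilyl)oxy]methyl}-7-methyl-2-methylidenebicyclo[3.1.1]heptan-6-ylidene}propanenitrile | CC(C)(C)[Si](C)(C)OC[C@@]2(C)[C@@H]3[C@@H](O[Si](C)(C)C(C)(C)C)CC(=C)[C@H]2C3=C(C)C#N
F5 | step 9 | 2-{4-[(tert-butyldimethylsilyl)oxy]-7-{[(tert-butyldimethylsilyl)oxy]methyl}-7-methyl-2-methylidenebicyclo[3.1.1]heptan-6-yl}propanenitrile (side chain anti to the C2–C4 bridge, nitrile-bearing carbon as a mixture) | CC(C)(C)[Si](C)(C)OC[C@@]2(C)[C@@H]3[C@@H](O[Si](C)(C)C(C)(C)C)CC(=C)[C@H]2[C@@H]3C(C)C#N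
F6 | step 9 | 2-{4-[(tert-butyldimethylsilyl)oxy]-7-{[(tert-butyldimethylsilyl)oxy]methyl}-7-methyl-2-methylidenebicyclo[3.1.1]heptan-6-yl}-2-methylpropanenitrile | CC(C)(C)[Si](C)(C)OC[C@@]2(C)[C@@H]3[C@@H](O[Si](C)(C)C(C)(C)C)CC(=C)[C@H]2[C@@H]3C(C)(C)C#N
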